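**Retrosynthetic overview**

1. Target 10 is oxacyclohentriacontan-2-one: one 31-membered ring (C1–C30 plus the ring oxygen; C1 is the carbonyl carbon, C30 the O-bound CH2) and no stereocentre.
2. 10 ⇐ cyclic 1,3-diyne 9 (C12≡C13–C14≡C15) by hydrogenation; 9 ⇐ open-chain bis-terminal-alkyne ester 7 by oxidative C(sp)–C(sp) coupling of C13 with C14 (Eglinton coupling), two acetylide carbons of like, nucleophilic polarity.
3. 7 ⇐ esterification of tridec-12-ynoic acid 2 (C1–C13) with heptadec-16-yn-1-ol 6 (C14–C30); 2 from 11-bromoundecanoic acid and acetylide, 6 from propargyl alcohol and 1-bromotetradecane followed by an alkyne zipper.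
4. Enabling feature: C13–C14 lies inside the unbroken polymethylene run C2–C30 of the 31-membered ring, twelve and seventeen bonds from the only functional group (the lactone C1/O). C12–C15 can therefore be carried at the alkyne oxidation level, the linear C11–C16 rod is strain-free in so large a ring, and hydrogenation removes the unsaturation.
5. Ring order: there is only one ring; it is closed in step 5, and steps 1–4 only assemble the acyclic precursor.

Key step: step 5

Remark on the chemistry: the target is taken as the achiral lactone of 30-hydroxytriacontanoic acid (29 ring CH2 groups), so no stereochemical control is needed; carbons are numbered from the carbonyl carbon (C1) to the O-bound carbon (C30).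

**Route**

Step 1
Reactants: 1 11-bromoundecanoic acid
Product: 2 tridec-12-ynoic acid
Conditions: LiC≡CH·H2NCH2CH2NH2 (2.5 equiv), DMSO, 10 °C → rt; then 1 M HCl
Reagents that add atoms: lithium acetylide–ethylenediamine complex, [Li+].[C-]#C.NCCN
Why: SN2 alkylation of an acetylide, in which the first equivalent converts the acid into its unreactive lithium carboxylate and the second displaces the primary bromide in DMSO, a transformation with close precedent for ω-bromoalkanoic acids.

Step 2
Reactants: 3 prop-2-yn-1-ol (propargyl alcohol), 4 1-bromotetradecane
Product: 5 heptadec-2-yn-1-ol
Conditions: 3, n-BuLi (2.1 equiv), THF/DMPU 4:1, −78 → −20 °C; then 4 (0.9 equiv), −20 °C → rt; H2O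
Reagents that add atoms: none
Why: C-alkylation of the propargyl alcohol dianion (acetylide alkylation), the sp carbanion being far more nucleophilic than the aggregated lithium alkoxide, with DMPU accelerating the SN2 displacement of the primary bromide.

Step 3
Reactants: 5 heptadec-2-yn-1-ol
Product: 6 heptadec-16-yn-1-ol
Conditions: KH (4.5 equiv), H2N(CH2)3NH2, rt; then 5, 0 °C → rt; ice-water
Reagents that add atoms: none
Why: Alkyne zipper reaction, in which potassium 3-aminopropylamide moves the triple bond along the chain by propargyl–allenyl proton shifts, the C1 alkoxide blocking one direction and irreversible formation of the terminal potassium acetylide pulling the equilibrium fourteen positions to the chain end without any change in carbon count.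

Step 4
Reactants: 2 tridec-12-ynoic acid, 6 heptadec-16-yn-1-ol
Product: 7 heptadec-16-yn-1-yl tridec-12-ynoate
Conditions: TsOH·H2O (5 mol %), toluene, reflux, Dean–Stark trap
Reagents that add atoms: none
Why: Fischer esterification driven to completion by azeotropic removal of water, the terminal alkynes being inert to catalytic sulfonic acid in dry toluene, so the two fragments can be used in equimolar amounts.

Step 5
Reactants: 7 heptadec-16-yn-1-yl tridec-12-ynoate
Product: 9 oxacyclohentriaconta-13,15-diyn-2-one, via dicopper bis-acetylide 8 (not isolated)
Conditions: Cu(OAc)2 (10 equiv), pyridine/Et2O 4:1, 40 °C, syringe-pump addition of 7 over 24 h (final concentration about 1 mM), then 12 h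
Reagents that add atoms: none
Why: Pyridine-assisted cupration of both terminal C–H bonds by Cu(OAc)2 gives the alkynyl copper species 8, whose two alkynyl ligands meet in an acetate-bridged dinuclear complex of divalent copper and are joined by reductive elimination, each copper leaving as CuOAc with monovalent copper. The closest known reaction type is the Eglinton (Glaser-type) oxidative homocoupling of terminal alkynes, which is used intramolecularly under high dilution to close macrocyclic 1,3-diynes, large-ring diyne lactones included. The single ring, the 31-membered lactone, closes in a head-to-tail macrocyclisation that forms the C13–C14 bond and leaves both triple bonds inside the ring (endo mode). No stereocentre is formed. The step needs ring closure to win over intermolecular coupling, which should be secured by slow addition of 7 into a large excess of Cu(OAc)2, by the strain-free fit of the linear C11–C16 diyne rod in a ring of this size, and by the absence of any other acidic or oxidisable site, the ester being inert to copper acetylides. It joins two carbons of the same nucleophilic polarity, which a polar disconnection of this remote CH2–CH2 bond could not do.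

Step 6
Reactants: 9 oxacyclohentriaconta-13,15-diyn-2-one
Product: 10 oxacyclohentriacontan-2-one (30-triacontanolide)
Conditions: H2 (1 atm), 10% Pd/C, EtOAc, rt (after filtration of 9 through silica to remove copper residues)
Reagents that add atoms: none
Why: Exhaustive heterogeneous hydrogenation of the conjugated diyne (four equivalents of H2) to the polymethylene chain, the lactone being inert to Pd/C and H2 at ambient temperature and pressure.

**Compound list**

1 | 11-bromoundecanoic acid | OC(=O)CCCCCCCCCCBr | starting material
2 | tridec-12-ynoic acid | C#CCCCCCCCCCCC(=O)O | intermediate
3 | prop-2-yn-1-ol (propargyl alcohol) | C#CCO | starting material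
4 | 1-bromotetradecane | CCCCCCCCCCCCCCBr | starting material
5 | heptadec-2-yn-1-ol | CCCCCCCCCCCCCCC#CCO | intermediate
6 | heptadec-16-yn-1-ol | C#CCCCCCCCCCCCCCCCO | intermediate
7 | heptadec-16-yn-1-yl tridec-12-ynoate | C#CCCCCCCCCCCC(=O)OCCCCCCCCCCCCCCCC#C | intermediate
8 | dicopper bis-acetylide of 7 (each terminal alkyne carbon bound to an acetate-bearing divalent copper; not isolated) | CC(=O)O[Cu]C#CCCCCCCCCCCC(=O)OCCCCCCCCCCCCCCCC#C[Cu]OC(C)=O | intermediate
9 | oxacyclohentriaconta-13,15-diyn-2-one | O=C1CCCCCCCCCCC#CC#CCCCCCCCCCCCCCCCO1 | intermediate
10 | oxacyclohentriacontan-2-one (30-triacontanolide) | O=C1CCCCCCCCCCCCCCCCCCCCCCCCCCCCCO1 | target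

**Step count and risks**

Total step count: 6. Longest linear sequence: 5 steps (steps 2, 3, 4, 5, 6).

Steps most likely to fail:

1. Step 5. Intermolecular oxidative coupling may outrun ring closure, and because the C–C bond formation is irreversible, linear and cyclic oligomers would not be corrected. The fallback sets out from 7 and comes back to the route at 10. Double anti-Markovnikov hydroboration–oxidation of both terminal alkynes (dicyclohexylborane, THF, 0 °C; then NaBO3·4H2O) should give the dialdehyde 17-oxoheptadecyl 13-oxotridecanoate F1. Intramolecular McMurry coupling (TiCl3(DME)1.5, Zn–Cu couple, DME, reflux, syringe-pump addition) then joins the same two carbons, C13 and C14, on the low-valent titanium surface, where both carbonyl groups of one molecule are bound and ring size matters little. This should give (E)-oxacyclohentriacont-14-en-2-one F2, with any Z isomer converging in the next operation. The ester is only moderately tolerant of the titanium reagent, so contact time should be kept short. Hydrogenation (H2, 10% Pd/C, EtOAc) then gives 10.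

2. Step 2. The SN2 displacement by the aggregated dilithio species may be sluggish with the long-chain bromide, leaving room for E2 elimination and O-alkylation. The fallback sets out from 4 and comes back at 5. Bromide 4 is treated with LiC≡CH·H2NCH2CH2NH2 in DMSO to give hexadec-1-yne F3, an acetylide alkylation on a neutral substrate. Lithiation of this alkyne (n-BuLi, THF, −78 °C) and addition to paraformaldehyde then gives 5, so the C1–C2 bond of 5 is the one formed, not the C3–C4 bond.

3. Step 1. E2 elimination of the bromide and base-induced migration of the new terminal triple bond may compete while the substrate is present as a poorly soluble lithium carboxylate. The fallback sets out from 3 and comes back at 2. The dianion of 3 (n-BuLi, THF/DMPU) is alkylated with commercial 1-bromodecane to give tridec-2-yn-1-ol F4. The alkyne zipper (KH, H2N(CH2)3NH2) moves the triple bond to the terminus to give tridec-12-yn-1-ol F5. Jones oxidation (CrO3, H2SO4, acetone, 0 °C) then gives 2, so the carboxyl group is introduced only after the alkyne is in place.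

Further compounds
F1 | step 5 | 17-oxoheptadecyl 13-oxotridecanoate | O=CCCCCCCCCCCCC(=O)OCCCCCCCCCCCCCCCCC=O
F2 | step 5 | (E)-oxacyclohentriacont-14-en-2-one | O=C1CCCCCCCCCCC/C=C/CCCCCCCCCCCCCCCCO1
F3 | step 2 | hexadec-1-yne | C#CCCCCCCCCCCCCCC
F4 | step 1 | tridec-2-yn-1-ol | CCCCCCCCCCC#CCO
F5 | step 1 | tridec-12-yn-1-ol | C#CCCCCCCCCCCCO
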